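The readings were generated by integration with constants of no real substance, and the scatter is random.

At late times, as the free monomer passes into chains, the units in chains per initiator charged climb towards the inverse of the loading, 200, in oak and maple alike. At 2.5 h neither has got there, so the question is how far each has come.

| flask | free monomer | transfer agent | protic impurity | initiator | remark | time |
|---|---|---|---|---|---|---|
| Wednesday's | 0.059 M | 0.50 mM | 1 mM | 0.5 mol% | run made earlier |  |
| Sunday's | 0.089 M | 0.50 mM | 1 mM | 0.5 mol% | run made earlier |  |
| oak | 0.050 M | 0.500 mM | 1.00 mM | 0.5 mol% |  | 2.5 h |
| maple | 0.080 M | 0.500 mM | 1.00 mM | 0.5 mol% |  | 2.5 h |

| run | time / h | monomer in chains / % |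
|---|---|---|
| Wednesday's | 0.417 | 10 |
| Wednesday's | 0.833 | 30 |
| Wednesday's | 1.33 | 43 |
| Wednesday's | 1.50 | 48 |
| Wednesday's | 2.00 | 60 |
| Wednesday's | 2.50 | 64 |
| Sunday's | 0.200 | 7 |
| Sunday's | 0.333 | 15 |
| Sunday's | 0.500 | 22 |
| Sunday's | 0.833 | 39 |
| Sunday's | 1.50 | 62 |
| Sunday's | 2.50 | 79 |

(each reading ± 2 percentage points)

- the average divides the monomer in chains by the number of chains begun, living and dead together
- what may be going on: free monomer + initiator -> living end + monomer in chains; free monomer + living end -> monomer in chains + living end; living end + transfer agent -> dead chain; free monomer + initiator -> spent initiator; protic impurity + free monomer -> quenched substrate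
- the earlier runs do not show the number of chains; that part of a forecast is a guess

- which of the two ends with the longer chains by the average number of monomer units in a chain (chains begun, living or dead) ("neither" if they lie within 10%) (oak / maple / neither)
- average number of monomer units in a chain (chains begun, living or dead) at the end, oak
- average number of monomer units in a chain (chains begun, living or dead) at the end, maple

I count time constants elapsed, the logarithm of the inverse of the unreacted fraction, as for a pseudo-first-order decay. The last readings give 1.02 for Wednesday's run and 1.56 for Sunday's. That ratio of 1.53 matches the ratio of charges, 1.51, so at this loading the count grows with the charge. Scaling by charge, I expect 57.9% in chains for oak and 75.4% for maple.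

Dividing by the loading gives 116 for oak and 151 for maple. This n is the monomer units in chains per initiator charged, the chain length if every initiator began a chain. Maple leads by a factor of 1.30, outside the 10% margin, and any common share of starters leaves that factor alone. But one number is not enough for the lengths: the length is n over that share, and the readings do not show it.

The forecast says maple, with 160 for oak and 210 for maple; of the share of initiator that begins chains it says “I guess about 0.7”.

The flasks give maple, with 359 for oak and 469 for maple, and the gap between the two is due to the difference in concentration of free monomer.

    free monomer + initiator → living end + monomer in chains (k = 0.504 /M/min)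
    free monomer + living end → monomer in chains + living end, rate k2*[living end]*[free monomer] (k = 85.6 /M/min)
    living end + transfer agent → dead chain (kL = 0.699 /M/min)
    free monomer + initiator → spent initiator (k = 1.01 /M/min)
    protic impurity + free monomer → quenched substrate (k = 27.0 /M/min)

Oak's 59.7% in chains makes n 119, against an average of 359, because part of the initiator passes into spent initiator: 0.333% of the free monomer charged, with 0.058% of the initiator left at 2.50 h. With that step taken away, oak's average is 203. The two initiator steps have the same partners, so the share of initiator that begins chains is 0.333, and n over that share returns 359 for oak. The neighbour flask like oak, with 0.12 mol% of initiator and 20.0% in chains, has n of 166, which over the share gives 500, and its simulated length is 500.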